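Count the reagent.

all flasks: solid substrate 0.50 mM; reagent 0.475 mM
- alder: base 0.014 mM; temperature 2 °C; run made earlier
- elm: base 0.022 mM; temperature 19 °C; run made earlier
- blue: base 0.0100 mM; temperature −5 °C; time 12 min
- ochre: base 0.0100 mM; at −5 °C until 4.0 min, from then on at 25 °C; time 12 min
- violet: base 0.0100 mM; temperature 25 °C; time 12 min

| run | time / min | product / % | solid substrate / % |
|---|---|---|---|
| alder | 2.00 | 2.6 | 47.3 |
| alder | 4.00 | 79.8 | 0.1 |
| alder | 6.00 | 92.4 | 0 |
| alder | 8.00 | 94.1 | 0.5 |
| alder | 10.0 | 94.3 | 0 |
| alder | 12.0 | 94.7 | 0 |
| elm | 0.250 | 0.3 | 61.3 |
| elm | 0.833 | 3.5 | 48.2 |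
| elm | 1.33 | 10.0 | 43.6 |
| elm | 2.00 | 69.0 | 0.1 |
| elm | 3.00 | 90.5 | 0.3 |
| elm | 4.00 | 93.3 | 0 |

(standard deviation of a reading: 0.3 percentage points)

- as a solid, counted per litre of solution: solid substrate
- what was read earlier has a scatter of 0.3 percentage points, one standard deviation
- at the start none of the solid substrate is in solution
- what has only dissolved of solid substrate counts as not reacted

* the flask that comes out highest in amount of product, in percent of the solid substrate charged, or "all alike" when all lie within 1.5 percentage points (blue / ochre / violet / all alike)
* product at the end, in percent of the solid substrate charged, blue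
* product at the end, in percent of the solid substrate charged, ochre
* product at the end, in percent of the solid substrate charged, violet

1. The main step first. I take one reagent spent per product, so reagent charge over solid substrate charge gives 95.0%: this is the product ceiling, with reagent as the limiting reagent. In alder the last reading, 94.7%, lies within 0.3 percentage points of it.

2. Add dissolving. At 2.00 min alder reads 47.3% as solid and 2.6% as product, so 50.1% is dissolved and unreacted. I take dissolving to spend no reagent, so the reagent count stays.

3. Add the burst. Between 2.00 min and 4.00 min alder's product jumps from 2.6% to 79.8%. A tail follows: the gap to the ceiling is 2.6 points at 6.00 min and 0.9 points at 8.00 min. So in alder product closes on the ceiling as the clock runs.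

4. Put in the clock. Elm at 2.00 min resembles alder at 4.00 min, a stretch of 2.00, but base and temperature changed together. Setting base aside and scaling by temperature, blue stretches alder's clock by 1.33. Blue's 12 min then matches alder at 9.02 min, so I reckon blue between 94.1% and 94.3%. Violet is warmer than elm and runs 3.00 times as long as elm's last reading, so I put it on the ceiling. Ochre has 8.00 min warm, and I put it there too. My answer is all alike.

5. The forecast gives 93.5% for blue, lower than my reckoning, 94.3% for ochre and 94.5% for violet, with all alike, reasoning that “All should finish near the ceiling”.

6. The flasks give 94.6% for blue, 95.0% for ochre and 95.0% for violet: all alike.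

    starting material + reagent + released group → product + 2 released group (k = 1.20 × 10⁶ L² mol⁻² s⁻¹, Ea = 19.0 kJ mol⁻¹)
    starting material + reagent → product + released group (k = 5.30 L mol⁻¹ s⁻¹, Ea = 48.0 kJ mol⁻¹)
    base + released group ⇌ salt, settled at all times (K = 8.70 × 10⁶ L mol⁻¹, ΔH = −51.0 kJ mol⁻¹)
    solid substrate ⇌ starting material, rate k4*(cs4 - [starting material]) while solid is left; crystals form when [starting material] > cs4 (solubility = 0.250 mM, k = 0.100 s⁻¹)
    (constants at 25 °C)

Both product-forming reactions spend one reagent per product, and in violet at 0.539 min the one with released group uses reagent 1.8 times as fast as the plain one. At 12.0 min violet has 0% of its reagent left and holds 5.00% as starting material, against the 5.00% of the solid substrate charge that lies beyond the reagent charge.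

7. Take violet with 0.19 mM of reagent instead. The ceiling scales to 38.0%. That flask gives 38.0%, with 0% of its reagent left, 50.0% as starting material and 12.0% as solid substrate.

(All runs are calculated for an exercise; the scatter is artificial.)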